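**Retrosynthetic overview**
- The ten-membered ring is closed last, by ring-closing metathesis at the (Z)-C1=C10 olefin of an acyclic diene that already carries the trans α-methylene-γ-lactone and the C8 ester; global desilylation then gives the target.
- The C8 ester comes from Steglich esterification with the TBS-protected (S)-Roche acid.
- C7 and C8 are set by a Zn-Barbier allylation (C7–C8 bond) of 3-methylbut-3-enal with a (5R)-3-(bromomethyl)butenolide, which turns the butenolide into the α-methylene lactone.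
- The butenolide (first ring, C6 set) comes from an asymmetric Nozaki–Hiyama–Kishi coupling/lactonisation (C6–C7 bond) of a (Z)-enal with a (Z)-β-iodoacrylate.
- The (Z)-enal comes from syn-carbocupration of a silyloxy ynoate; the iodoacrylate from an iodide-promoted Baylis–Hillman coupling of methyl propiolate with formaldehyde.

Assumption: C-numbers in the comments follow germacrane numbering of the target (lactone oxygen on C6, ester oxygen on C8, ring olefins C1=C10 and C4=C5, hydroxymethyl carbon C15).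

**Route**

Step 1
Reactants: 1 tert-butyl(diphenyl)(prop-2-yn-1-yloxy)silane
Product: 3 methyl 4-{[tert-butyl(diphenyl)silyl]oxy}but-2-ynoate, via lithium acetylide 2 (not isolated)
Conditions: n-BuLi, THF, −78 °C; ClCO2Me, −78 → 0 °C
Reagents that add atoms: methyl chloroformate COC(Cl)=O
Why: Deprotonation of the terminal alkyne and C-acylation of the lithium acetylide by the chloroformate gives the ynoate, with no stereocentre formed.

Step 2
Reactants: 3 methyl 4-{[tert-butyl(diphenyl)silyl]oxy}but-2-ynoate; 4 but-3-en-1-ylmagnesium bromide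
Product: 6 methyl (2Z)-3-({[tert-butyl(diphenyl)silyl]oxy}methyl)hepta-2,6-dienoate, via but-3-enylcopper 5 (not isolated)
Conditions: 4, CuI (1:1), THF, −40 °C; 3, −78 °C; sat. aq NH4Cl at −78 °C
Reagents that add atoms: none
Why: Syn-carbocupration of the ynoate followed by cold protonation puts the butenyl group and the new hydrogen cis, so the ester ends up cis to the CH2OSi group (2Z), which is the C4=C5 geometry of the target.

Step 3
Reactants: 6 methyl (2Z)-3-({[tert-butyl(diphenyl)silyl]oxy}methyl)hepta-2,6-dienoate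
Product: 7 (2Z)-3-({[tert-butyl(diphenyl)silyl]oxy}methyl)hepta-2,6-dien-1-ol
Conditions: i-Bu2AlH (2.5 equiv), CH2Cl2, −78 °C; aq. potassium sodium tartrate
Reagents that add atoms: none
Why: 1,2-Reduction of the enoate by the aluminium hydride gives the allylic alcohol without touching the silyl ether or the olefin geometry.

Step 4
Reactants: 7 (2Z)-3-({[tert-butyl(diphenyl)silyl]oxy}methyl)hepta-2,6-dien-1-ol
Product: 8 (2Z)-3-({[tert-butyl(diphenyl)silyl]oxy}methyl)hepta-2,6-dienal
Conditions: MnO2 (activated, excess), CH2Cl2, rt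
Reagents that add atoms: none
Why: Allylic oxidation with MnO2 is neutral and heterogeneous, so the (Z)-enal forms without isomerisation of the trisubstituted double bond.

Step 5
Reactants: 9 methyl prop-2-ynoate
Product: 10 methyl (2Z)-2-(hydroxymethyl)-3-iodoprop-2-enoate
Conditions: MgI2 (1.2 equiv), monomeric CH2O (from cracked paraformaldehyde), CH2Cl2, 0 °C
Reagents that add atoms: formaldehyde C=O; magnesium diiodide [Mg+2].[I-].[I-]
Why: Iodide-promoted Morita–Baylis–Hillman-type coupling (iodide conjugate addition, then aldol of the iodo-allenolate with formaldehyde anti to iodine) gives the (Z)-β-iodoacrylate with iodine cis to the ester.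

Step 6
Reactants: 10 methyl (2Z)-2-(hydroxymethyl)-3-iodoprop-2-enoate
Product: 11 methyl (2Z)-2-({[tert-butyl(dimethyl)silyl]oxy}methyl)-3-iodoprop-2-enoate
Conditions: TBSOTf, 2,6-lutidine, CH2Cl2, −78 °C
Reagents that add atoms: tert-butyldimethylsilyl trifluoromethanesulfonate CC(C)(C)[Si](C)(C)OS(=O)(=O)C(F)(F)F
Why: Silylation with the silyl triflate and a non-nucleophilic base protects the allylic hydroxyl without addition–elimination at the β-iodoacrylate.

Step 7
Reactants: 8 (2Z)-3-({[tert-butyl(diphenyl)silyl]oxy}methyl)hepta-2,6-dienal; 11 methyl (2Z)-2-({[tert-butyl(dimethyl)silyl]oxy}methyl)-3-iodoprop-2-enoate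
Product: 14 (5R)-3-({[tert-butyl(dimethyl)silyl]oxy}methyl)-5-[(1Z)-2-({[tert-butyl(diphenyl)silyl]oxy}methyl)hexa-1,5-dien-1-yl]furan-2(5H)-one, via alkenylchromium dichloride 12 (not isolated), via hydroxy ester 13 (not isolated)
Conditions: CrCl2 (3.5 equiv), NiCl2 (2 mol %), (S)-N-[2-(4-isopropyl-4,5-dihydro-1,3-oxazol-2-yl)-6-methylphenyl]methanesulfonamide (3.8 equiv, recovered), Et3N, THF, rt; aq. work-up; PPTS (cat.), CH2Cl2
Reagents that add atoms: none
Why: Nozaki–Hiyama–Kishi coupling in which the alkenylchromium adds 1,2 to the enal with retention of the (Z)-acrylate geometry and the cis alkoxide lactonises onto the methyl ester; the chiral sulfonamide–oxazoline ligand on trivalent chromium is chosen to direct attack to the Si face of the aldehyde, which sets the (5R) centre (C6), and the mirror-image ligand is used if a test run shows the opposite sense.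

Step 8
Reactants: 14 (5R)-3-({[tert-butyl(dimethyl)silyl]oxy}methyl)-5-[(1Z)-2-({[tert-butyl(diphenyl)silyl]oxy}methyl)hexa-1,5-dien-1-yl]furan-2(5H)-one
Product: 15 (5R)-3-(bromomethyl)-5-[(1Z)-2-({[tert-butyl(diphenyl)silyl]oxy}methyl)hexa-1,5-dien-1-yl]furan-2(5H)-one
Conditions: Ph3PBr2 (1.1 equiv), CH2Cl2, 0 °C
Reagents that add atoms: triphenylphosphine dibromide BrP(Br)(c1ccccc1)(c1ccccc1)c1ccccc1
Why: Direct silyl ether to bromide exchange (SN2 of bromide on the alkoxyphosphonium ion) converts the primary allylic TBS ether while the bulkier TBDPS ether and the stereocentre stay untouched.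

Step 9
Reactants: 16 3-methylbut-3-en-1-ol
Product: 17 3-methylbut-3-enal
Conditions: Dess–Martin periodinane, NaHCO3, CH2Cl2, 0 °C; solution used at once
Reagents that add atoms: none
Why: Buffered Dess–Martin oxidation gives the β,γ-unsaturated aldehyde without migration of the double bond into conjugation.

Step 10
Reactants: 15 (5R)-3-(bromomethyl)-5-[(1Z)-2-({[tert-butyl(diphenyl)silyl]oxy}methyl)hexa-1,5-dien-1-yl]furan-2(5H)-one; 17 3-methylbut-3-enal
Product: 19 (4R,5R)-5-[(1Z)-2-({[tert-butyl(diphenyl)silyl]oxy}methyl)hexa-1,5-dien-1-yl]-4-[(1S)-1-hydroxy-3-methylbut-3-en-1-yl]-3-methylideneoxolan-2-one, via allylzinc bromide 18 (not isolated)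
Conditions: Zn dust, THF/sat. aq NH4Cl, 0 °C → rt; 17 (3 equiv)
Reagents that add atoms: none
Why: Zinc Barbier allylation in which the allylzinc reacts at its γ-carbon (SE2′) through a chair Zimmerman–Traxler transition state on the face anti to the alkenyl group at the γ-lactone carbon, giving the trans-lactone (C7) and, because the ring fixes the E-type allyl geometry, the anti (1S) carbinol (C8).

Step 11
Reactants: 20 methyl (2S)-3-hydroxy-2-methylpropanoate
Product: 21 methyl (2S)-3-{[tert-butyl(dimethyl)silyl]oxy}-2-methylpropanoate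
Conditions: TBSCl, imidazole, DMF, rt
Reagents that add atoms: tert-butyldimethylsilyl chloride CC(C)(C)[Si](C)(C)Cl
Why: Imidazole-mediated silylation of the primary alcohol leaves the α-stereocentre of the Roche ester untouched.

Step 12
Reactants: 21 methyl (2S)-3-{[tert-butyl(dimethyl)silyl]oxy}-2-methylpropanoate
Product: 22 (2S)-3-{[tert-butyl(dimethyl)silyl]oxy}-2-methylpropanoic acid
Conditions: LiOH, THF/MeOH/H2O, 0 °C → rt; 1 M HCl to pH 4 at 0 °C
Reagents that add atoms: lithium hydroxide [Li+].[OH-]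
Why: Mild saponification cleaves the methyl ester without epimerising the α-centre or β-eliminating the silyloxy group.

Step 13
Reactants: 19 (4R,5R)-5-[(1Z)-2-({[tert-butyl(diphenyl)silyl]oxy}methyl)hexa-1,5-dien-1-yl]-4-[(1S)-1-hydroxy-3-methylbut-3-en-1-yl]-3-methylideneoxolan-2-one; 22 (2S)-3-{[tert-butyl(dimethyl)silyl]oxy}-2-methylpropanoic acid
Product: 23 (1S)-1-{(2R,3R)-2-[(1Z)-2-({[tert-butyl(diphenyl)silyl]oxy}methyl)hexa-1,5-dien-1-yl]-4-methylidene-5-oxooxolan-3-yl}-3-methylbut-3-en-1-yl (2S)-3-{[tert-butyl(dimethyl)silyl]oxy}-2-methylpropanoate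
Conditions: DIC, DMAP (cat.), CH2Cl2, 0 °C → rt
Reagents that add atoms: none
Why: Steglich esterification acylates the secondary alcohol with retention at both stereocentres under conditions too mild for translactonisation.

Step 14
Reactants: 23 (1S)-1-{(2R,3R)-2-[(1Z)-2-({[tert-butyl(diphenyl)silyl]oxy}methyl)hexa-1,5-dien-1-yl]-4-methylidene-5-oxooxolan-3-yl}-3-methylbut-3-en-1-yl (2S)-3-{[tert-butyl(dimethyl)silyl]oxy}-2-methylpropanoate
Product: 24 (3aR,4S,6Z,10Z,11aR)-10-({[tert-butyl(diphenyl)silyl]oxy}methyl)-6-methyl-3-methylidene-2-oxo-2,3,3a,4,5,8,9,11a-octahydrocyclodeca[b]furan-4-yl (2S)-3-{[tert-butyl(dimethyl)silyl]oxy}-2-methylpropanoate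
Conditions: second-generation Hoveyda–Grubbs catalyst RuCl2(H2IMes)(=CH-C6H4-2-O-i-Pr) (15 mol %, two portions), toluene, 0.5 mM, 80 °C, Ar sparge
Reagents that add atoms: none
Why: Ring-closing metathesis between the monosubstituted vinyl group and the 1,1-disubstituted methallyl olefin releases ethene and closes the ten-membered ring, where the trisubstituted olefin is expected to form ring-cis (6Z), while the α-methylene lactone and the existing trisubstituted olefin are too electron-poor or hindered to compete.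

Step 15
Reactants: 24 (3aR,4S,6Z,10Z,11aR)-10-({[tert-butyl(diphenyl)silyl]oxy}methyl)-6-methyl-3-methylidene-2-oxo-2,3,3a,4,5,8,9,11a-octahydrocyclodeca[b]furan-4-yl (2S)-3-{[tert-butyl(dimethyl)silyl]oxy}-2-methylpropanoate
Product: 25 (3aR,4S,6Z,10Z,11aR)-10-(hydroxymethyl)-6-methyl-3-methylidene-2-oxo-2,3,3a,4,5,8,9,11a-octahydrocyclodeca[b]furan-4-yl (2S)-3-hydroxy-2-methylpropanoate
Conditions: HF·pyridine (excess), pyridine/THF, 0 °C → rt
Reagents that add atoms: none
Why: Fluoride-mediated desilylation under buffered conditions removes both silyl ethers and leaves the α-methylene lactone, the ester and all stereocentres intact.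

**Compound list**
1 | tert-butyl(diphenyl)(prop-2-yn-1-yloxy)silane | C#CCO[Si](c1ccccc1)(c1ccccc1)C(C)(C)C | starting material
2 | {3-{[tert-butyl(diphenyl)silyl]oxy}prop-1-yn-1-yl}lithium | [Li]C#CCO[Si](c1ccccc1)(c1ccccc1)C(C)(C)C | intermediate (not isolated)
3 | methyl 4-{[tert-butyl(diphenyl)silyl]oxy}but-2-ynoate | COC(=O)C#CCO[Si](c1ccccc1)(c1ccccc1)C(C)(C)C | intermediate
4 | but-3-en-1-ylmagnesium bromide | C=CCC[Mg]Br | starting material
5 | but-3-en-1-ylcopper | [Cu]CCC=C | intermediate (not isolated)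
6 | methyl (2Z)-3-({[tert-butyl(diphenyl)silyl]oxy}methyl)hepta-2,6-dienoate | COC(=O)/C=C(\CO[Si](c1ccccc1)(c1ccccc1)C(C)(C)C)CCC=C | intermediate
7 | (2Z)-3-({[tert-butyl(diphenyl)silyl]oxy}methyl)hepta-2,6-dien-1-ol | OC/C=C(\CO[Si](c1ccccc1)(c1ccccc1)C(C)(C)C)CCC=C | intermediate
8 | (2Z)-3-({[tert-butyl(diphenyl)silyl]oxy}methyl)hepta-2,6-dienal | O=C/C=C(\CO[Si](c1ccccc1)(c1ccccc1)C(C)(C)C)CCC=C | intermediate
9 | methyl prop-2-ynoate | COC(=O)C#C | starting material
10 | methyl (2Z)-2-(hydroxymethyl)-3-iodoprop-2-enoate | COC(=O)/C(CO)=C\I | intermediate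
11 | methyl (2Z)-2-({[tert-butyl(dimethyl)silyl]oxy}methyl)-3-iodoprop-2-enoate | COC(=O)/C(CO[Si](C)(C)C(C)(C)C)=C\I | intermediate
12 | [(1Z)-2-({[tert-butyl(dimethyl)silyl]oxy}methyl)-3-methoxy-3-oxoprop-1-en-1-yl]chromium dichloride | COC(=O)/C(CO[Si](C)(C)C(C)(C)C)=C\[Cr](Cl)Cl | intermediate (not isolated)
13 | methyl (2Z,4R,5Z)-2-({[tert-butyl(dimethyl)silyl]oxy}methyl)-6-({[tert-butyl(diphenyl)silyl]oxy}methyl)-4-hydroxydeca-2,5,9-trienoate | COC(=O)/C(CO[Si](C)(C)C(C)(C)C)=C\[C@H](O)/C=C(\CO[Si](c1ccccc1)(c1ccccc1)C(C)(C)C)CCC=C | intermediate (not isolated)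
14 | (5R)-3-({[tert-butyl(dimethyl)silyl]oxy}methyl)-5-[(1Z)-2-({[tert-butyl(diphenyl)silyl]oxy}methyl)hexa-1,5-dien-1-yl]furan-2(5H)-one | CC(C)(C)[Si](C)(C)OCC1=C[C@@H](/C=C(\CO[Si](c2ccccc2)(c2ccccc2)C(C)(C)C)CCC=C)OC1=O | intermediate
15 | (5R)-3-(bromomethyl)-5-[(1Z)-2-({[tert-butyl(diphenyl)silyl]oxy}methyl)hexa-1,5-dien-1-yl]furan-2(5H)-one | BrCC1=C[C@@H](/C=C(\CO[Si](c2ccccc2)(c2ccccc2)C(C)(C)C)CCC=C)OC1=O | intermediate
16 | 3-methylbut-3-en-1-ol | CC(=C)CCO | starting material
17 | 3-methylbut-3-enal | CC(=C)CC=O | intermediate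
18 | bromo{[(5R)-5-[(1Z)-2-({[tert-butyl(diphenyl)silyl]oxy}methyl)hexa-1,5-dien-1-yl]-2-oxo-2,5-dihydrofuran-3-yl]methyl}zinc | Br[Zn]CC1=C[C@@H](/C=C(\CO[Si](c2ccccc2)(c2ccccc2)C(C)(C)C)CCC=C)OC1=O | intermediate (not isolated)
19 | (4R,5R)-5-[(1Z)-2-({[tert-butyl(diphenyl)silyl]oxy}methyl)hexa-1,5-dien-1-yl]-4-[(1S)-1-hydroxy-3-methylbut-3-en-1-yl]-3-methylideneoxolan-2-one | C=C1C(=O)O[C@H](/C=C(\CO[Si](c2ccccc2)(c2ccccc2)C(C)(C)C)CCC=C)[C@H]1[C@@H](O)CC(C)=C | intermediate
20 | methyl (2S)-3-hydroxy-2-methylpropanoate | COC(=O)[C@@H](C)CO | starting material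
21 | methyl (2S)-3-{[tert-butyl(dimethyl)silyl]oxy}-2-methylpropanoate | COC(=O)[C@@H](C)CO[Si](C)(C)C(C)(C)C | intermediate
22 | (2S)-3-{[tert-butyl(dimethyl)silyl]oxy}-2-methylpropanoic acid | OC(=O)[C@@H](C)CO[Si](C)(C)C(C)(C)C | intermediate
23 | (1S)-1-{(2R,3R)-2-[(1Z)-2-({[tert-butyl(diphenyl)silyl]oxy}methyl)hexa-1,5-dien-1-yl]-4-methylidene-5-oxooxolan-3-yl}-3-methylbut-3-en-1-yl (2S)-3-{[tert-butyl(dimethyl)silyl]oxy}-2-methylpropanoate | C=C1C(=O)O[C@H](/C=C(\CO[Si](c2ccccc2)(c2ccccc2)C(C)(C)C)CCC=C)[C@H]1[C@@H](OC(=O)[C@@H](C)CO[Si](C)(C)C(C)(C)C)CC(C)=C | intermediate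
24 | (3aR,4S,6Z,10Z,11aR)-10-({[tert-butyl(diphenyl)silyl]oxy}methyl)-6-methyl-3-methylidene-2-oxo-2,3,3a,4,5,8,9,11a-octahydrocyclodeca[b]furan-4-yl (2S)-3-{[tert-butyl(dimethyl)silyl]oxy}-2-methylpropanoate | C=C1C(=O)O[C@@H]2/C=C(\CO[Si](c3ccccc3)(c3ccccc3)C(C)(C)C)CC/C=C(/C)C[C@H](OC(=O)[C@@H](C)CO[Si](C)(C)C(C)(C)C)[C@@H]12 | intermediate
25 | (3aR,4S,6Z,10Z,11aR)-10-(hydroxymethyl)-6-methyl-3-methylidene-2-oxo-2,3,3a,4,5,8,9,11a-octahydrocyclodeca[b]furan-4-yl (2S)-3-hydroxy-2-methylpropanoate | C=C1C(=O)O[C@@H]2/C=C(\CO)CC/C=C(/C)C[C@H](OC(=O)[C@@H](C)CO)[C@@H]12 | target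

**Step count**
Total steps: 15. Longest linear sequence: 10 (steps 1, 2, 3, 4, 7, 8, 10, 13, 14, 15); the side branches are steps 5–6, step 9 and steps 11–12.

**Steps most likely to fail**

Step 7 is the asymmetric Nozaki–Hiyama–Kishi union. The face selectivity depends on the ligand and is not established for this enal, and the doubly allylic lactone carbon can lose configuration under base. The fallback sets out from 8 and comes back at 14. Catalytic asymmetric alkynylation of 8 with commercial tert-butyl(dimethyl)(prop-2-yn-1-yloxy)silane (C#CCO[Si](C)(C)C(C)(C)C; ProPhenol ligand antipode that delivers the alkyne to the Si face, Me2Zn, toluene, 0 °C) gives the propargylic alcohol (4R,5Z)-1-{[tert-butyl(dimethyl)silyl]oxy}-6-({[tert-butyl(diphenyl)silyl]oxy}methyl)deca-5,9-dien-2-yn-4-ol F1. Hydroxyl-directed trans-hydroalumination with NaAlH2(OCH2CH2OCH3)2 in THF, then I2 at −78 °C, gives the vinyl iodide (2Z,4R,5Z)-1-{[tert-butyl(dimethyl)silyl]oxy}-6-({[tert-butyl(diphenyl)silyl]oxy}methyl)-2-iododeca-2,5,9-trien-4-ol F2 with iodine cis to the carbinol carbon. Carbonylative lactonisation (PdCl2(PPh3)2 cat., CO 1 atm, K2CO3, THF, 45 °C) closes the butenolide 14.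

Step 10 is the Barbier allylation. The diastereoselectivity at the carbinol, γ- versus α-attack, and isomerisation of the labile aldehyde 17 are the concerns. The fallback sets out from 15 and comes back at 19, forming the C8–C9 bond under reagent control instead. Zn-Barbier reaction of 15 with aqueous formaldehyde gives (4R,5R)-5-[(1Z)-2-({[tert-butyl(diphenyl)silyl]oxy}methyl)hexa-1,5-dien-1-yl]-4-(hydroxymethyl)-3-methylideneoxolan-2-one F3, in which only the ring centre is new. Dess–Martin oxidation gives the aldehyde (2R,3S)-2-[(1Z)-2-({[tert-butyl(diphenyl)silyl]oxy}methyl)hexa-1,5-dien-1-yl]-4-methylidene-5-oxooxolane-3-carbaldehyde F4. Brown methallylboration (2-methylallyl-B(Ipc)2 made from (−)-Ipc2BOMe and 2-methylallylmagnesium chloride, Et2O, −78 °C, ethanolamine work-up) adds to the Si face of the aldehyde and gives 19.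

Step 14 is the ring-closing metathesis. Ring strain in the ten-membered diene, dimerisation through the terminal vinyl group and E/Z control are the concerns. The fallback sets out from 19 and comes back at 24, moving the ring closure in front of the acylation. Metathesis of the free hydroxy lactone 19 (same catalyst, high dilution), where a small hydroxyl group replaces the bulky acyloxy group next to the methallyl arm, gives the macrocyclic alcohol (3aR,4S,6Z,10Z,11aR)-10-({[tert-butyl(diphenyl)silyl]oxy}methyl)-4-hydroxy-6-methyl-3-methylidene-3a,4,5,8,9,11a-hexahydrocyclodeca[b]furan-2(3H)-one F5. Esterification of this with 22 (DIC, DMAP cat., CH2Cl2) gives 24.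

**Further compounds**
F1 | step 7 | (4R,5Z)-1-{[tert-butyl(dimethyl)silyl]oxy}-6-({[tert-butyl(diphenyl)silyl]oxy}methyl)deca-5,9-dien-2-yn-4-ol | CC(C)(C)[Si](C)(C)OCC#C[C@H](O)/C=C(\CO[Si](c1ccccc1)(c1ccccc1)C(C)(C)C)CCC=C
F2 | step 7 | (2Z,4R,5Z)-1-{[tert-butyl(dimethyl)silyl]oxy}-6-({[tert-butyl(diphenyl)silyl]oxy}methyl)-2-iododeca-2,5,9-trien-4-ol | CC(C)(C)[Si](C)(C)OC/C(I)=C/[C@H](O)/C=C(\CO[Si](c1ccccc1)(c1ccccc1)C(C)(C)C)CCC=C
F3 | step 10 | (4R,5R)-5-[(1Z)-2-({[tert-butyl(diphenyl)silyl]oxy}methyl)hexa-1,5-dien-1-yl]-4-(hydroxymethyl)-3-methylideneoxolan-2-one | C=C1C(=O)O[C@H](/C=C(\CO[Si](c2ccccc2)(c2ccccc2)C(C)(C)C)CCC=C)[C@H]1CO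
F4 | step 10 | (2R,3S)-2-[(1Z)-2-({[tert-butyl(diphenyl)silyl]oxy}methyl)hexa-1,5-dien-1-yl]-4-methylidene-5-oxooxolane-3-carbaldehyde | C=C1C(=O)O[C@H](/C=C(\CO[Si](c2ccccc2)(c2ccccc2)C(C)(C)C)CCC=C)[C@H]1C=O
F5 | step 14 | (3aR,4S,6Z,10Z,11aR)-10-({[tert-butyl(diphenyl)silyl]oxy}methyl)-4-hydroxy-6-methyl-3-methylidene-3a,4,5,8,9,11a-hexahydrocyclodeca[b]furan-2(3H)-one | C=C1C(=O)O[C@@H]2/C=C(\CO[Si](c3ccccc3)(c3ccccc3)C(C)(C)C)CC/C=C(/C)C[C@H](O)[C@@H]12
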